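## Analysis of the target

Fragransin B1 (16) is a 2,5-diaryl-3,4-dimethyltetrahydrofuran lignan: one oxolane ring (O1, C2 to C5) carries a 4-hydroxy-3,5-dimethoxyphenyl group on C2 and on C5 and a methyl group on C3 and on C4. All four ring carbons are stereocentres, with both aryl groups on one face and both methyl groups on the other, that is 2,3-trans, 3,4-cis, 4,5-trans. A mirror plane through O1 and the midpoint of C3–C4 makes the compound meso, (2R,3R,4S,5S), so only relative configuration has to be controlled. The sensitive sites are the two electron-rich phenols and the two ring C–O bonds, which are benzylic to para-oxygenated arenes and ionise in acid. That lability allows C2 and C5 to be corrected under thermodynamic control, but it also opens paths to elimination, Friedel–Crafts closure onto the second arene and hydrogenolysis. The real difficulty is the cis relation of the methyl groups at C3 and C4, which cannot be epimerised and must be built kinetically. The plan is built on the C3–C4 bond, which the mirror plane bisects: the same aryl-bearing oxygenated methine and methyl-bearing carbon sit on either side of it, and two cis methyl groups are exactly what delivery of H2 to one face of a C3=C4 ring alkene must produce. Ring-closing metathesis of a symmetrical bis(2-methylallyl) ether can form that alkene.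

## Retrosynthetic reasoning

**16 from 14.** The first retrosynthetic move cuts no skeletal bond; it releases the configuration at C2 and C5. Each of these carbons is a para-hydroxybenzylic ether carbon, so in acid the C2–O or C5–O bond opens reversibly and recloses. The isomer with each aryl group trans to its neighbouring methyl group is the most stable of the three that share cis methyl groups. 16 can therefore come from the all-cis isomer 14 by way of the mono-epimer 15, and only C3 and C4 need to be right earlier. The forward step must equilibrate C2 and C5 without touching C3 and C4.

**14 from 13, and 13 from 12.** The phenols are carried as benzyl ethers (13), which survive organomagnesium reagents, strong base and metathesis and come off by hydrogenolysis. Removing the two hydrogens at C3 and C4 from 13 leads to the 2,5-dihydrofuran 12. The cut is made there because it puts the alkene on the symmetry element, so syn hydrogenation gives cis methyl groups whichever face is used. The forward reaction needs a catalyst that saturates a tetrasubstituted alkene without cleaving the allylic, benzylic C–O bonds.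

**12 from 11.** The C3=C4 double bond is cut, each alkene carbon regaining a terminal methylene. This is the only scission that leaves two identical halves joined through oxygen alone, the bis(2-methylallyl) ether 11. The forward reaction is a ring-closing metathesis to a tetrasubstituted alkene in a five-membered ring. It makes no stereocentre, so the racemic form of 11 is as useful as the meso form.

**11 from 10, and 10 from 9 and 8.** The direct symmetrical cut, dehydrative dimerisation of alcohol 5 in acid, is not used. The cation from 5 is a 1-aryl-2-methylallyl cation, which can be captured at its terminal methylene to give the conjugated, transposed ether and can also cyclise onto its own electron-rich ring. Instead, one C–O bond is made under basic conditions from alkoxide 9, and the second carbinol carbon enters at the aldehyde oxidation level as the chloride 8. The N,O-acetal 10 then loses its benzotriazolyl group to the Grignard reagent 4 through an oxocarbenium ion that has no allylic alternative. The C–isopropenyl bond at that carbon is therefore the last bond formed before the key step.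

**5 and 8 from 3, and 3 from 1 and 2.** Alcohol 5 comes from addition of 4 to aldehyde 3. Chloride 8 comes from the same aldehyde and benzotriazole 6 through hemiaminal 7. Aldehyde 3 is the benzyl ether of syringaldehyde 1, made with 2. Both halves of the target thus come from one aldehyde.

## Alternatives that were turned down

**Alternative 1:** The ring is cut at C3–C4 and C5–O into two unlike halves: the β-ketoester A1 (C2, C3 and an ester on C3 as a masked methyl group) and the propenylarene A2 (C4, C5). In the forward key step Mn(OAc)3, a one-electron oxidant of trivalent manganese, turns A1 into its α-radical, which adds to the methyl-bearing alkene carbon of A2. The benzylic radical is oxidised further and the ketone oxygen closes the 4,5-dihydrofuran A3 with aryl and methyl trans at C4/C5.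
- For: it is convergent, makes two ring bonds in one operation by a well-tried radical annulation of aryl alkenes, and sets one aryl/methyl trans relation directly.
- Against: A3 carries an ester where the target has a methyl group, which costs about three redox operations. The C2=C3 enol ether, tetrasubstituted and aryl-conjugated, must then be hydrogenated anti to the single C4 methyl group to give the cis methyl pair. The electron-rich alkene A2 is itself open to one-electron oxidation by the reagent. A symmetrical target is built from two different halves.
- Comparison: this route is stronger in that its C–C bond formation is intermolecular and robust. The chosen route has no group to excise, draws both halves from one aldehyde, and gets the cis methyl pair from syn addition to a symmetrical alkene, not from the facial bias of one methyl group.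

**Alternative 2:** The ring is cut at C5–O and C2–C3 into the donor–acceptor cyclopropane A4 and aldehyde 3. In the forward key step Sn(OTf)2, a Lewis acid of divalent tin, binds the geminal diester. The oxygen of 3 opens the ring at the aryl-bearing carbon with inversion, and the malonate carbon closes on the aldehyde carbon to give the tetrahydrofuran A5.
- For: three of the four stereocentres (C2, C4, C5) arrive with the right relative configuration, 2,5-cis aryl groups and 4,5-trans. The electron-rich aryl donor is well suited and the step is catalytic.
- Against: C3 is a quaternary diester. It needs dealkoxycarbonylation (Krapcho) and then conversion of the remaining ester to methyl, about four operations. The C3 configuration must end cis to the C4 methyl group and trans to the C2 aryl group, and the only handle is epimerisation next to the ester, where those two preferences oppose each other. An invertive opening gives 4,5-trans only from the cyclopropane with aryl and methyl cis, the less accessible isomer. With so strong a donor the ring may open to a zwitterion and lose that stereochemical information.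
- Comparison: this route is stronger at C2 and C5, which need no late equilibration. It leaves unsolved the cis methyl pair, which the chosen route fixes by construction at the price of one equilibration step.

**Alternative 3:** The ring is cut at C2–O and C2–C3, so that C2 with its aryl group is added as a carbene from the diazo compound A7 across the O=C–C=C unit of the tiglyl ketone A6. In the forward key step Cu(MeCN)4PF6, a monovalent copper catalyst with a bipyridine ligand, transfers the arylcarbene to the ketone oxygen. The vinyl carbonyl ylide closes by six-electron electrocyclisation to the 2,3-dihydrofuran A8 with aryl and methyl trans at C2/C3.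
- For: A8 contains every carbon of the target and no surplus group, and differs from the protected skeleton only by H2. It is the shortest route on paper and sets one aryl/methyl trans relation in the ring-forming step.
- Against: A7 is a donor-only aryldiazomethane on a very electron-rich ring. It is unstable and prone to azine formation, carbene dimerisation and cyclopropanation of A6, whereas this mode of annulation is established for acceptor-substituted diazo compounds. The C4=C5 enol ether must still be hydrogenated anti to the C3 methyl group, with cleavage of the allylic, benzylic C–O bond in competition, and C5 then needs the same acid equilibration.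
- Comparison: this route is at least as good in step and atom economy. The chosen route places its risk in a ring closure with precedent on the same alkene type, avoids a hazardous diazo compound, and hydrogenates a symmetrical alkene whose outcome does not depend on facial bias.

Key step: step 5

Remark on the chemistry: step 4 sets the second carbinol centre without control, so each of the numbers 11, 12, 13 and 14 stands for a mixture of two diastereomers that is carried on unseparated; the structure named and drawn is the member of the meso series, the second member (from the racemic form of 11) differs only in the configuration of one aryl-bearing carbon, and the two series meet in step 8.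

## Route

**Step 1**
Reactants: 1 syringaldehyde (4-hydroxy-3,5-dimethoxybenzaldehyde); 2 benzyl bromide
Product: 3 4-benzyloxy-3,5-dimethoxybenzaldehyde
Conditions: K2CO3, DMF, 60 °C
Reagents that add atoms: none
Why: Williamson etherification of the phenol; the benzyl ether masks the acidic OH through the organomagnesium, NaH and metathesis steps and is removed late by hydrogenolysis.

**Step 2**
Reactants: 3 4-benzyloxy-3,5-dimethoxybenzaldehyde; 4 isopropenylmagnesium bromide
Product: 5 rac-1-(4-benzyloxy-3,5-dimethoxyphenyl)-2-methylprop-2-en-1-ol
Conditions: CH2=C(CH3)MgBr, THF, −78 to 0 °C; aq NH4Cl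
Reagents that add atoms: none
Why: Grignard 1,2-addition to a non-enolisable aryl aldehyde. The carbinol centre forms racemic, which does not matter because C2 and C5 are equilibrated in step 8; the work-up is kept non-acidic because this alcohol ionises easily.

**Step 3**
Reactants: 3 4-benzyloxy-3,5-dimethoxybenzaldehyde; 6 1H-benzotriazole
Product: 8 rac-1-[chloro(4-benzyloxy-3,5-dimethoxyphenyl)methyl]-1H-benzotriazole, via hemiaminal 7 (not isolated)
Conditions: toluene, rt; then SOCl2, 0 °C to rt; volatiles removed, used crude
Reagents that add atoms: thionyl chloride, O=S(Cl)Cl
Why: Benzotriazole adds to the aldehyde to give hemiaminal 7, whose hydroxyl is exchanged for chloride by SOCl2 (the known preparation of 1-(α-chloroalkyl)benzotriazoles). The product is a masked, storable form of the aryl oxocarbenium ion at the aldehyde oxidation level.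

**Step 4**
Reactants: 5 rac-1-(4-benzyloxy-3,5-dimethoxyphenyl)-2-methylprop-2-en-1-ol; 8 rac-1-[chloro(4-benzyloxy-3,5-dimethoxyphenyl)methyl]-1H-benzotriazole; 4 isopropenylmagnesium bromide
Product: 11 meso-bis[1-(4-benzyloxy-3,5-dimethoxyphenyl)-2-methylprop-2-enyl] ether (formed in admixture with its racemic diastereomer), via sodium alkoxide 9 (not isolated), via benzotriazolyl ether 10 (not isolated)
Conditions: NaH, THF, 0 °C; then 8, 0 °C to rt; then CH2=C(CH3)MgBr, THF–toluene, rt to 60 °C; aq NH4Cl; Et3N-washed silica
Reagents that add atoms: none
Why: Benzotriazole-mediated ether synthesis: alkoxide 9 displaces chloride from 8 to give the N,O-acetal 10, and the Grignard reagent then replaces the benzotriazolyl group through an aryl-stabilised oxocarbenium ion. Neither C–O bond passes through the free 1-aryl-2-methylallyl cation, so allylic transposition and cyclisation onto the arene are avoided; 10 is not isolated because it would hydrolyse on silica. The new carbinol centre forms without control, so 11 is obtained as its meso and racemic diastereomers together, and the mixture is taken on as such.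

**Step 5**
Reactants: 11 meso-bis[1-(4-benzyloxy-3,5-dimethoxyphenyl)-2-methylprop-2-enyl] ether (in admixture with its racemic diastereomer)
Product: 12 cis-(2R,5S)-2,5-bis(4-benzyloxy-3,5-dimethoxyphenyl)-3,4-dimethyl-2,5-dihydrofuran (in admixture with its trans isomer)
Conditions: RuCl2(H2IMes)(=CH-C6H4-2-OiPr) (second-generation Hoveyda–Grubbs catalyst, 10 mol%), 1,4-benzoquinone (10 mol%), toluene, 80 °C, Ar sparge
Reagents that add atoms: none
Why: After release of the chelating styrenyl ether the propagating Ru=CH2 species adds to one isopropenyl group of 11 and, with loss of ethylene, gives a ruthenium alkylidene at C3 that bears the methyl group and the carbinol carbon; intramolecular (2+2) cycloaddition onto the second isopropenyl group and cycloreversion of the ruthenacyclobutane release the C3=C4 alkene and regenerate Ru=CH2. The closest known reaction type is the ring-closing metathesis of bis(2-methylallyl) ethers and related 2,2'-disubstituted 1,6-dienes to 3,4-dimethyl five-membered rings with N-heterocyclic-carbene ruthenium catalysts. The one ring formed is the 2,5-dihydrofuran, closed at C3–C4 by cycloaddition of the tethered alkylidene, a five-membered closure in which O1, C2 and C5 are already connected. No stereocentre is created: C2 and C5 pass through unchanged, so the meso member of 11 gives the cis dihydrofuran drawn for 12 and the racemic member gives the trans isomer. The step needs cyclisation to win over intermolecular metathesis and over hydride-induced alkene migration into the enol ether position; 1,1-disubstituted alkenes are poor intermolecular partners, the two fully substituted carbinol carbons favour the folded rotamer, removal of ethylene makes closure irreversible and benzoquinone intercepts ruthenium hydrides. The neutral conditions leave the acid-labile bis-benzylic ether and the benzyl ethers untouched.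

**Step 6**
Reactants: 12 cis-(2R,5S)-2,5-bis(4-benzyloxy-3,5-dimethoxyphenyl)-3,4-dimethyl-2,5-dihydrofuran (in admixture with its trans isomer)
Product: 13 (2R,3S,4R,5S)-2,5-bis(4-benzyloxy-3,5-dimethoxyphenyl)-3,4-dimethyltetrahydrofuran (meso all-cis isomer; in admixture with its epimer at one aryl-bearing carbon)
Conditions: H2 (20 bar), [Ir(cod)(PCy3)(py)]PF6 (Crabtree catalyst, 5 mol%), CH2Cl2, rt
Reagents that add atoms: none
Why: Homogeneous hydrogenation with a cationic iridium catalyst that reduces tetrasubstituted alkenes and does not hydrogenolyse benzyl or allylic C–O bonds; both hydrogens arrive on one face, so the C3 and C4 methyl groups must be cis. In the cis member of 12 the face opposite the two aryl groups is open and the all-cis isomer drawn for 13 results; in the trans member the two faces are equivalent and the product has one aryl group cis and one trans to the methyl pair. Any epimerisation at C2 or C5 is harmless because these centres are equilibrated in step 8.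

**Step 7**
Reactants: 13 (2R,3S,4R,5S)-2,5-bis(4-benzyloxy-3,5-dimethoxyphenyl)-3,4-dimethyltetrahydrofuran (in admixture with its epimer at one aryl-bearing carbon)
Product: 14 4,4'-[(2R,3S,4R,5S)-3,4-dimethyltetrahydrofuran-2,5-diyl]bis(2,6-dimethoxyphenol) (meso all-cis isomer; in admixture with its epimer at one aryl-bearing carbon)
Conditions: H2 (1 atm), Pd/C, EtOAc–MeOH, rt, stopped after uptake of 2 equiv
Reagents that add atoms: none
Why: Hydrogenolysis of the aryl benzyl ethers over Pd/C; the ring C–O bonds are now saturated, hindered dialkyl benzylic ethers and cleave more slowly. Both members of 13 are debenzylated in the same way.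

**Step 8**
Reactants: 14 4,4'-[(2R,3S,4R,5S)-3,4-dimethyltetrahydrofuran-2,5-diyl]bis(2,6-dimethoxyphenol) (in admixture with its epimer at one aryl-bearing carbon)
Product: 16 fragransin B1 [meso-(2R,3R,4S,5S)-4,4'-(3,4-dimethyltetrahydrofuran-2,5-diyl)bis(2,6-dimethoxyphenol)], via mono-epimer 15 (not isolated)
Conditions: CF3CO2H (0.2 equiv), CH2Cl2, 0 °C to rt, followed until the isomer composition is constant
Reagents that add atoms: none
Why: Acid-catalysed benzylic epimerisation by SN1 ring opening and reclosure: protonation of O1 and heterolysis of C2–O or C5–O gives a para-hydroxybenzylic cation (a protonated quinone methide) that the tethered hydroxyl recaptures reversibly from either face, while C3 and C4 are not involved. The all-cis isomer 14 inverts at one aryl-bearing carbon to 15 and 15 inverts at the other to 16; the second member of 14, which comes from the racemic series, is 15 itself and enters the same equilibrium. The isomer with each aryl group trans to its neighbouring methyl group has the fewest cis aryl/methyl contacts and should be the thermodynamic product of the cis-dimethyl series, as is known for 2,5-diaryltetrahydrofuran and furofuran lignans.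

## Compound list

1 | syringaldehyde (4-hydroxy-3,5-dimethoxybenzaldehyde) | COc1cc(C=O)cc(OC)c1O | starting material
2 | benzyl bromide | BrCc1ccccc1 | starting material
3 | 4-benzyloxy-3,5-dimethoxybenzaldehyde | COc1cc(C=O)cc(OC)c1OCc1ccccc1 | intermediate
4 | isopropenylmagnesium bromide | C=C(C)[Mg]Br | starting material
5 | rac-1-(4-benzyloxy-3,5-dimethoxyphenyl)-2-methylprop-2-en-1-ol | CC(=C)C(O)c1cc(OC)c(OCc2ccccc2)c(OC)c1 | intermediate
6 | 1H-benzotriazole | c1ccc2[nH]nnc2c1 | starting material
7 | rac-(1H-benzotriazol-1-yl)(4-benzyloxy-3,5-dimethoxyphenyl)methanol (hemiaminal, not isolated) | OC(c1cc(OC)c(OCc2ccccc2)c(OC)c1)n1nnc2ccccc21 | intermediate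
8 | rac-1-[chloro(4-benzyloxy-3,5-dimethoxyphenyl)methyl]-1H-benzotriazole | ClC(c1cc(OC)c(OCc2ccccc2)c(OC)c1)n1nnc2ccccc21 | intermediate
9 | sodium 1-(4-benzyloxy-3,5-dimethoxyphenyl)-2-methylprop-2-en-1-olate (sodium alkoxide of 5, not isolated) | CC(=C)C([O-])c1cc(OC)c(OCc2ccccc2)c(OC)c1.[Na+] | intermediate
10 | 1-{(4-benzyloxy-3,5-dimethoxyphenyl)[1-(4-benzyloxy-3,5-dimethoxyphenyl)-2-methylprop-2-enyloxy]methyl}-1H-benzotriazole (diastereomer mixture, not isolated) | CC(=C)C(OC(c1cc(OC)c(OCc2ccccc2)c(OC)c1)n1nnc2ccccc21)c1cc(OC)c(OCc2ccccc2)c(OC)c1 | intermediate
11 | meso-(R,S)-bis[1-(4-benzyloxy-3,5-dimethoxyphenyl)-2-methylprop-2-enyl] ether (drawn; carried in admixture with its racemic (R,R)/(S,S) diastereomer) | C=C(C)[C@H](c1cc(OC)c(OCc2ccccc2)c(OC)c1)O[C@H](c1cc(OC)c(OCc2ccccc2)c(OC)c1)C(C)=C | intermediate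
12 | cis-(2R,5S)-2,5-bis(4-benzyloxy-3,5-dimethoxyphenyl)-3,4-dimethyl-2,5-dihydrofuran (meso, drawn; carried in admixture with its racemic trans (2S,5S)/(2R,5R) isomer) | CC1=C(C)[C@H](c2cc(OC)c(OCc3ccccc3)c(OC)c2)O[C@@H]1c1cc(OC)c(OCc2ccccc2)c(OC)c1 | intermediate
13 | (2R,3S,4R,5S)-2,5-bis(4-benzyloxy-3,5-dimethoxyphenyl)-3,4-dimethyltetrahydrofuran (meso, all-cis, drawn; carried in admixture with its racemic 2,3-trans-3,4-cis-4,5-cis epimer) | COc1cc([C@H]2O[C@@H](c3cc(OC)c(OCc4ccccc4)c(OC)c3)[C@@H](C)[C@H]2C)cc(OC)c1OCc1ccccc1 | intermediate
14 | 4,4'-[(2R,3S,4R,5S)-3,4-dimethyltetrahydrofuran-2,5-diyl]bis(2,6-dimethoxyphenol) (meso, all-cis, drawn; carried in admixture with its epimer at one aryl-bearing carbon, which is 15) | COc1cc([C@H]2O[C@@H](c3cc(OC)c(O)c(OC)c3)[C@@H](C)[C@H]2C)cc(OC)c1O | intermediate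
15 | rac-4,4'-[(2S,3S,4R,5S)-3,4-dimethyltetrahydrofuran-2,5-diyl]bis(2,6-dimethoxyphenol) (2,3-trans, 3,4-cis, 4,5-cis; one enantiomer drawn; not isolated) | COc1cc([C@H]2O[C@H](c3cc(OC)c(O)c(OC)c3)[C@H](C)[C@@H]2C)cc(OC)c1O | intermediate
16 | fragransin B1, 4,4'-[(2R,3R,4S,5S)-3,4-dimethyltetrahydrofuran-2,5-diyl]bis(2,6-dimethoxyphenol) (meso) | COc1cc([C@H]2O[C@@H](c3cc(OC)c(O)c(OC)c3)[C@H](C)[C@@H]2C)cc(OC)c1O | target

## Step count and least certain steps

Total step count: 8. Longest linear sequence: 7 (steps 1, 2, 4, 5, 6, 7, 8; step 3 is a one-step branch from 3).

**Step 5 (key step).** The most likely failure is catalyst decay before turnover. The disubstituted alkylidene next to a branched carbinol carbon forms slowly, and closure to a tetrasubstituted alkene is slow as well. Ruthenium hydrides formed meanwhile can move a double bond into the enol ether position and consume the diene. A less hindered catalyst of the same family, RuCl2(1,3-di-o-tolylimidazolidin-2-ylidene)(=CH-C6H4-2-OiPr), would be the first adjustment; the fallback proper changes the bond-forming reaction.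
Fallback, setting out from 11 and coming back at 12: the C3=C4 bond is made by reductive carbonyl coupling in place of metathesis. Oxidative cleavage of both isopropenyl groups of 11 (OsO4 cat., NaIO4, 2,6-lutidine, dioxane–water) gives bis[1-(4-benzyloxy-3,5-dimethoxyphenyl)-2-oxopropyl] ether F1 with loss of two molecules of formaldehyde. Intramolecular McMurry coupling of F1 (TiCl3(DME)1.5, Zn–Cu couple, DME, reflux, slow addition) should then join the two ketone carbons to the tetrasubstituted alkene of 12. Five-membered ring closure of a 1,5-diketone is a favourable case of this coupling, and it is indifferent to the degree of substitution of the alkene. Both diastereomers of F1 serve, as both members of 12 do. The point to watch is reductive loss of the α-alkoxy group by the low-valent titanium.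

**Step 4.** The likely failures are heterolysis of the wrong C–O bond at the oxocarbenium stage, with loss of the 1-aryl-2-methylallyl group, and hydrolysis of the moisture-sensitive chloride 8 before the alkoxide captures it.
Fallback, setting out from 3 and 5 and coming back at 11: Pinnick oxidation of 3 (NaClO2, NaH2PO4, 2-methylbut-2-ene) gives 4-benzyloxy-3,5-dimethoxybenzoic acid F2. Steglich esterification of F2 with 5 (DCC, DMAP) gives 1-(4-benzyloxy-3,5-dimethoxyphenyl)-2-methylprop-2-enyl 4-benzyloxy-3,5-dimethoxybenzoate F3. Reductive acetylation of the ester (iBu2AlH, −78 °C; then Ac2O, pyridine, DMAP) gives acetoxy(4-benzyloxy-3,5-dimethoxyphenyl)methyl 1-(4-benzyloxy-3,5-dimethoxyphenyl)-2-methylprop-2-enyl ether F4. BF3·OEt2-promoted substitution of the acetate by potassium isopropenyltrifluoroborate, CH2=C(CH3)BF3K, at low temperature then gives 11, again as both diastereomers.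

**Step 6.** The likely failures are slow uptake on the trans member of 12, where each face carries one aryl group, and iridium-hydride migration of the double bond to the 2,3-position, which would remove the guarantee of cis methyl groups. Dehydrogenation to the furan is a further possibility.
Fallback, setting out from 12 and coming back at 14: DDQ in toluene dehydrogenates both members of 12 to the same 2,5-bis(4-benzyloxy-3,5-dimethoxyphenyl)-3,4-dimethylfuran F5, which has no stereocentre. Hydrogenation of F5 over Pd/C under pressure should add all four hydrogens to one face of the flat ring and cleave the benzyl ethers in the same operation, giving the all-cis bisphenol 14, after which step 8 follows.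

**Step 8.** The likely failure is overshoot of the opened cation. Loss of the C3 proton would scramble C3 and leak into the trans-dimethyl series; the cation could also close onto the second arene to give an aryltetralin, or alkylate another phenol intermolecularly.
Fallback, setting out from 13 and coming back at 16: the equilibration is moved to the benzyl ether stage, where no quinone methide can form. BF3·OEt2 in CH2Cl2 at −20 °C should convert both members of 13 into (2R,3R,4S,5S)-2,5-bis(4-benzyloxy-3,5-dimethoxyphenyl)-3,4-dimethyltetrahydrofuran F6, which can be purified as a non-polar meso compound. Hydrogenolysis of F6 (H2, Pd/C) then gives 16 directly.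

## Further compounds

F1 | step 5 | bis[1-(4-benzyloxy-3,5-dimethoxyphenyl)-2-oxopropyl] ether (diastereomer mixture) | CC(=O)C(OC(C(C)=O)c1cc(OC)c(OCc2ccccc2)c(OC)c1)c1cc(OC)c(OCc2ccccc2)c(OC)c1
F2 | step 4 | 4-benzyloxy-3,5-dimethoxybenzoic acid | COc1cc(C(=O)O)cc(OC)c1OCc1ccccc1
F3 | step 4 | rac-1-(4-benzyloxy-3,5-dimethoxyphenyl)-2-methylprop-2-enyl 4-benzyloxy-3,5-dimethoxybenzoate | CC(=C)C(OC(=O)c1cc(OC)c(OCc2ccccc2)c(OC)c1)c1cc(OC)c(OCc2ccccc2)c(OC)c1
F4 | step 4 | acetoxy(4-benzyloxy-3,5-dimethoxyphenyl)methyl 1-(4-benzyloxy-3,5-dimethoxyphenyl)-2-methylprop-2-enyl ether (diastereomer mixture) | CC(=C)C(OC(OC(C)=O)c1cc(OC)c(OCc2ccccc2)c(OC)c1)c1cc(OC)c(OCc2ccccc2)c(OC)c1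
F5 | step 6 | 2,5-bis(4-benzyloxy-3,5-dimethoxyphenyl)-3,4-dimethylfuran | Cc1c(C)c(-c2cc(OC)c(OCc3ccccc3)c(OC)c2)oc1-c1cc(OC)c(OCc2ccccc2)c(OC)c1
F6 | step 8 | (2R,3R,4S,5S)-2,5-bis(4-benzyloxy-3,5-dimethoxyphenyl)-3,4-dimethyltetrahydrofuran (meso) | COc1cc([C@H]2O[C@@H](c3cc(OC)c(OCc4ccccc4)c(OC)c3)[C@H](C)[C@@H]2C)cc(OC)c1OCc1ccccc1
A1 | alternative 1 | ethyl 3-(4-benzyloxy-3,5-dimethoxyphenyl)-3-oxopropanoate | CCOC(=O)CC(=O)c1cc(OC)c(OCc2ccccc2)c(OC)c1
A2 | alternative 1 | (E)-2-benzyloxy-1,3-dimethoxy-5-(prop-1-enyl)benzene | C/C=C/c1cc(OC)c(OCc2ccccc2)c(OC)c1
A3 | alternative 1 | ethyl trans-2,5-bis(4-benzyloxy-3,5-dimethoxyphenyl)-4-methyl-4,5-dihydrofuran-3-carboxylate (racemic, one enantiomer drawn) | CCOC(=O)C1=C(c2cc(OC)c(OCc3ccccc3)c(OC)c2)O[C@@H](c2cc(OC)c(OCc3ccccc3)c(OC)c2)[C@@H]1C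
A4 | alternative 2 | dimethyl cis-2-(4-benzyloxy-3,5-dimethoxyphenyl)-3-methylcyclopropane-1,1-dicarboxylate (racemic, one enantiomer drawn) | COC(=O)C1(C(=O)OC)[C@H](c2cc(OC)c(OCc3ccccc3)c(OC)c2)[C@@H]1C
A5 | alternative 2 | dimethyl 2,5-cis-4,5-trans-2,5-bis(4-benzyloxy-3,5-dimethoxyphenyl)-4-methyltetrahydrofuran-3,3-dicarboxylate (racemic, one enantiomer drawn) | COc1cc([C@H]2O[C@@H](c3cc(OC)c(OCc4ccccc4)c(OC)c3)[C@H](C)C2(C(=O)OC)C(=O)OC)cc(OC)c1OCc1ccccc1
A6 | alternative 3 | (E)-1-(4-benzyloxy-3,5-dimethoxyphenyl)-2-methylbut-2-en-1-one | C/C=C(\C)C(=O)c1cc(OC)c(OCc2ccccc2)c(OC)c1
A7 | alternative 3 | 2-benzyloxy-5-(diazomethyl)-1,3-dimethoxybenzene | [N-]=[N+]=Cc1cc(OC)c(OCc2ccccc2)c(OC)c1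
A8 | alternative 3 | trans-2,5-bis(4-benzyloxy-3,5-dimethoxyphenyl)-3,4-dimethyl-2,3-dihydrofuran (racemic, one enantiomer drawn) | COc1cc([C@H]2OC(c3cc(OC)c(OCc4ccccc4)c(OC)c3)=C(C)[C@@H]2C)cc(OC)c1OCc1ccccc1
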